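**Plan**

- Retrosynthetic cuts: the two ester C–O bonds; the allylic C–O bond at the isovalerate carbon, traced back by a 1,3-oxygen shift to a tertiary alcohol on the methyl-bearing alkene carbon; the tertiary C–OH of the five-membered ring (alkene hydration); the two five-ring bonds that tie a CH2–C=C(iPr) unit to the quaternary carbon and to the ring-fusion CH; the cycloheptenone back to a furan/oxyallyl [4+3] adduct.
- Enabling feature: with the aroyloxy-bearing carbon of the seven-membered ring as a ketone, the ring-fusion CH (α) and the methyl-bearing quaternary carbon (β) are the two carbons of a cycloheptenone. That enone is electrophilic at β and nucleophilic at α, the exact complement of an allenylsilane (nucleophilic CH2 end, vinyl-cation end after silyl shift).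
- Forward order: seven-membered carbocycle first (oxa-bridged [4+3] adduct, opened to the enone), five-membered ring in one annulation, then hydration, diol-to-alkene, oxygen transposition and two acylations. The ring alkene travels as a silylene-protected cis-diol so that the enone is not a dienone and the γ-oxygen steers the annulation.
- Stereochemistry: absolute configuration from chiral lithium amide enolisation of a meso ketone; quaternary carbon by attack anti to the γ-oxygen; cis ring fusion from the annulation; aroyloxy carbon by hydroxyl-directed hydride delivery; five-ring carbinol by convex-face hydration; isovalerate carbon by suprafacial [3,3] oxygen transfer.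

Key step: step 7

Assumption: the (R,R)-amide is taken to remove the α-hydrogen that gives enol ether 7 as drawn, by analogy with the unsubstituted oxabicyclic ketone; if the sense proves opposite, the (S,S)-amide is used and nothing else changes.

Step 1
Reactants: 1 2,5-dimethylfuran; 2 1,1,3,3-tetrabromopropan-2-one
Product: 4 meso-1,5-dimethyl-8-oxabicyclo[3.2.1]oct-6-en-3-one, via dibromo cycloadduct 3 (not isolated)
Conditions: Zn–Cu couple, THF, −10 °C to rt; then Zn–Cu couple, NH4Cl, MeOH, rt
Reagents that add atoms: none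
Why: Zinc reduces 2 to a dibromo-oxyallyl cation that adds across the 2,5-positions of the furan in a [4+3] cycloaddition, and the second zinc treatment removes both α-bromines; the product is meso, so nothing needs control.

Step 2
Reactants: 4 meso oxabicyclic enone
Product: 5 meso-6-exo,7-exo-dihydroxy-1,5-dimethyl-8-oxabicyclo[3.2.1]octan-3-one
Conditions: OsO4 (cat.), NMO, acetone/H2O, rt
Reagents that add atoms: N-methylmorpholine N-oxide C[N+]1([O-])CCOCC1; water O
Why: Upjohn dihydroxylation should occur on the exo face of the strained alkene, syn to the oxygen bridge and away from the ketone bridge, giving the meso cis-diol.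

Step 3
Reactants: 5 meso diol
Product: 6 meso-6,7-O-(di-tert-butylsilylene)-1,5-dimethyl-8-oxabicyclo[3.2.1]octan-3-one
Conditions: t-Bu2Si(OTf)2, 2,6-lutidine, CH2Cl2, 0 °C
Reagents that add atoms: di-tert-butylsilyl bis(trifluoromethanesulfonate) CC(C)(C)[Si](OS(=O)(=O)C(F)(F)F)(OS(=O)(=O)C(F)(F)F)C(C)(C)C
Why: Silylene protection of a cis-1,2-diol gives a compact dioxasilolane that should tolerate amide base, Lewis acid and TFA and keeps the ketone meso.

Step 4
Reactants: 6 meso silylene ketone
Product: 8 4,5-O-(di-tert-butylsilylene)-4,5-dihydroxy-3,6-dimethyl-6-(trimethylsilyloxy)cyclohept-2-en-1-one (oxygens at C4/C5/C6 mutually cis), via enol silyl ether 7 (not isolated)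
Conditions: lithium (R,R)-bis(1-phenylethyl)amide (from the amine and n-BuLi), LiCl, TMSCl, THF, −100 °C; then TMSOTf (10 mol%), CH2Cl2, −78 to −20 °C
Reagents that add atoms: chlorotrimethylsilane C[Si](C)(C)Cl
Why: Enantiotopic-proton-selective enolisation of a meso 8-oxabicyclo[3.2.1]octan-3-one by a C2-symmetric chiral lithium amide with internal silyl quench fixes the absolute configuration, and catalytic TMSOTf should then open the β-alkoxy enol ether by ionisation of the bridgehead C–O bond with silyl transfer to the tertiary oxygen.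

Step 5
Reactants: 9 3-(trimethylsilyl)prop-2-yn-1-ol
Product: 10 3-(trimethylsilyl)prop-2-yn-1-yl methanesulfonate
Conditions: MsCl, Et3N, CH2Cl2, 0 °C
Reagents that add atoms: methanesulfonyl chloride CS(=O)(=O)Cl
Why: Routine sulfonylation of a primary propargylic alcohol.

Step 6
Reactants: 10 propargylic mesylate
Product: 11 trimethyl(4-methylpenta-1,2-dien-3-yl)silane
Conditions: i-PrMgCl, CuBr, LiBr, THF, −70 °C to rt
Reagents that add atoms: isopropylmagnesium chloride CC(C)[Mg]Cl
Why: SN2′ substitution of a propargylic mesylate by an organocopper reagent attacks the silyl-bearing alkyne carbon and should give the 1-alkyl-1-silylallene.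

Step 7
Reactants: 8 γ-oxygenated β-methyl cycloheptenone; 11 allenylsilane
Product: 12 cis-fused 6-hydroxy-6,8a-dimethyl-3-(propan-2-yl)-7,8-(di-tert-butylsilylenedioxy)-2-(trimethylsilyl)-3a,5,6,7,8,8a-hexahydroazulen-4(1H)-one (8a-CH3 and 3a-H and 6-OH and both silylene oxygens on one face)
Conditions: TiCl4 (1.5 equiv), CH2Cl2, −78 to −40 °C; then 1 M HCl, THF, 0 °C
Reagents that add atoms: none
Why: Proposed new method: TiCl4 activates the enone, the CH2 terminus of the allenylsilane attacks the methyl-bearing β-carbon to give a β-silyl vinyl cation, a 1,2-silyl shift moves the charge to the isopropyl-bearing carbon, and the titanium enolate closes on it through its α-carbon, so the quaternary-carbon–CH2 bond and the ring-fusion-CH–C(iPr) bond form in one operation. The closest known reaction type is the Danheiser (trimethylsilyl)cyclopentene annulation of allenylsilanes with cyclic enones, extended here to a β,β-disubstituted enone by analogy with Sakurai allylations that build quaternary β-carbons. The five-membered ring closes by a 5-(enolexo)-endo-dig attack on the linear vinyl cation. The quaternary carbon is set by approach anti to the γ-oxygen of the fused dioxasilolane (methyl ends cis to that oxygen), and the ring-fusion hydrogen ends cis to methyl because the three-atom tether can only reach the enolate face it already occupies. The step needs conjugate over carbonyl addition and ring closure over loss of silicon from the vinyl cation; the soft silane/TiCl4 pair secures the first and the 1-alkyl group on the allene, which stabilises the rearranged cation, the second. The acidic work-up frees the tertiary hydroxyl that directs step 8.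

Step 8
Reactants: 12 vinylsilane hydroxy ketone
Product: 13 corresponding 4,6-diol (4-OH on the face opposite to the angular methyl)
Conditions: Me4NBH(OAc)3, MeCN/AcOH, −30 °C
Reagents that add atoms: none
Why: Evans–Saksena reduction: the tertiary β-hydroxyl binds boron and delivers hydride intramolecularly through a six-membered chair, which should give the 1,3-anti diol with the new hydroxyl on the face of the five-membered ring.

Step 9
Reactants: 13 diol
Product: 14 4-(4-acetoxybenzoate) of 13
Conditions: 4-acetoxybenzoyl chloride, Et3N, DMAP (cat.), CH2Cl2, 0 °C to rt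
Reagents that add atoms: 4-acetoxybenzoyl chloride CC(=O)Oc1ccc(cc1)C(Cl)=O
Why: DMAP-catalysed acylation should take the only secondary hydroxyl and leave the tertiary one.

Step 10
Reactants: 14 vinylsilane ester
Product: 15 cyclopentene ester (2-H in place of 2-SiMe3)
Conditions: TFA, wet CH2Cl2, 0 °C
Reagents that add atoms: none
Why: Protodesilylation: ipso protonation gives a tertiary β-silyl cation that loses silicon, so the double bond should stay where the annulation put it.

Step 11
Reactants: 15 cyclopentene ester
Product: 16 tertiary cyclopentanol (3-OH cis to the angular methyl and 3a-H; isopropyl on the concave face)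
Conditions: Mn(dpm)3 [Mn(C11H19O2)3] (cat.), PhSiH3, O2 (1 atm), i-PrOH/CH2Cl2, 0 °C
Reagents that add atoms: dioxygen O=O
Why: Mukaiyama hydration: hydrogen-atom transfer to the CH terminus gives the tertiary radical, which O2 should trap on the convex face of the cis-fused bicycle, anti to the adjacent aroyloxy-bearing ring carbon; no other alkene is present.

Step 12
Reactants: 16 silylene triol ester
Product: 17 7,8-diol (silylene removed)
Conditions: HF·pyridine, THF/pyridine, 0 °C
Reagents that add atoms: none
Why: Fluoride cleaves the silylene and should leave both esters and the tertiary alcohols untouched.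

Step 13
Reactants: 17 cis-7,8-diol
Product: 19 3,6-dihydroxy-6,8a-dimethyl-3-(propan-2-yl)-1,2,3,3a,4,5,6,8a-octahydroazulen-4-yl 4-acetoxybenzoate, via cyclic thionocarbonate 18 (not isolated)
Conditions: Cl2C=S, DMAP, CH2Cl2, 0 °C; then 1,3-dimethyl-2-phenyl-1,3,2-diazaphospholidine, THF, 40 °C
Reagents that add atoms: thiophosgene ClC(Cl)=S (its C=S is carried in 18 only)
Why: Corey–Winter olefination: the secondary cis-diol should form the thionocarbonate, and sulfur abstraction then gives a carbene that loses CO2 by syn-elimination, regenerating the cis ring alkene under neutral conditions that spare both esters.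

Step 14
Reactants: 19 tertiary allylic alcohol
Product: 20 3,8-dihydroxy-6,8a-dimethyl-3-(propan-2-yl)-1,2,3,3a,4,5,8,8a-octahydroazulen-4-yl 4-acetoxybenzoate (8-OH cis to the angular methyl)
Conditions: Ph3SiOReO3 (5 mol%), Et2O, −20 to 0 °C
Reagents that add atoms: none
Why: Rhenium-oxo catalysed 1,3-transposition of an allylic alcohol: the perrhenate ester should rearrange by a suprafacial [3,3] shift across the ring alkene, moving oxygen to the secondary carbon on the same face and forming the trisubstituted alkene, the thermodynamic isomer.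

Step 15
Reactants: 20 allylic alcohol
Product: 21 8-(3-methylbutanoate) of 20
Conditions: (i-BuCO)2O, DMAP, pyridine, CH2Cl2, rt
Reagents that add atoms: 3-methylbutanoic anhydride CC(C)CC(=O)OC(=O)CC(C)C
Why: DMAP-catalysed acylation should take the only secondary hydroxyl; the tertiary cyclopentanol is inert.

Step 16
Reactants: 21 phenolic acetate
Product: 22 target, (3S,3aS,4R,8R,8aR)-3-hydroxy-6,8a-dimethyl-8-(3-methylbutanoyloxy)-3-(propan-2-yl)-1,2,3,3a,4,5,8,8a-octahydroazulen-4-yl 4-hydroxybenzoate
Conditions: K2CO3 (0.2 equiv), MeOH, 0 °C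
Reagents that add atoms: none
Why: Phenolic acetates undergo methanolysis far faster than alkyl esters, and the phenoxide formed deactivates the benzoate carbonyl.

**Compound list**

1 | 2,5-dimethylfuran | Cc1ccc(C)o1 | starting material
2 | 1,1,3,3-tetrabromopropan-2-one | BrC(Br)C(=O)C(Br)Br | starting material
3 | 2,4-dibromo-1,5-dimethyl-8-oxabicyclo[3.2.1]oct-6-en-3-one (bromine epimers) | C[C@]12C=C[C@](C)(C(Br)C(=O)C1Br)O2 | intermediate
4 | meso-1,5-dimethyl-8-oxabicyclo[3.2.1]oct-6-en-3-one | C[C@]12C=C[C@](C)(CC(=O)C1)O2 | intermediate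
5 | meso-6-exo,7-exo-dihydroxy-1,5-dimethyl-8-oxabicyclo[3.2.1]octan-3-one | C[C@]12[C@@H](O)[C@@H](O)[C@](C)(CC(=O)C1)O2 | intermediate
6 | meso-6,7-O-(di-tert-butylsilylene) derivative of 5 | C[C@]12[C@@H](O[Si]3(C(C)(C)C)C(C)(C)C)[C@@H](O3)[C@](C)(CC(=O)C1)O2 | intermediate
7 | 3-(trimethylsilyloxy)-2-ene enol ether of 6, single enantiomer | C[C@]12[C@@H](O[Si]3(C(C)(C)C)C(C)(C)C)[C@@H](O3)[C@](C)(C=C(O[Si](C)(C)C)C1)O2 | intermediate
8 | 4,5-O-(di-tert-butylsilylene)-4,5-dihydroxy-3,6-dimethyl-6-(trimethylsilyloxy)cyclohept-2-en-1-one, three oxygens cis | C[C@]1(O[Si](C)(C)C)[C@@H](O[Si]3(C(C)(C)C)C(C)(C)C)[C@@H](O3)C(C)=CC(=O)C1 | intermediate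
9 | 3-(trimethylsilyl)prop-2-yn-1-ol | C[Si](C)(C)C#CCO | starting material
10 | 3-(trimethylsilyl)prop-2-yn-1-yl methanesulfonate | C[Si](C)(C)C#CCOS(C)(=O)=O | intermediate
11 | trimethyl(4-methylpenta-1,2-dien-3-yl)silane | C=C=C(C(C)C)[Si](C)(C)C | intermediate
12 | cis-fused vinylsilane hydroxy ketone (see step 7) | C[C@]1(O)[C@@H](O[Si]3(C(C)(C)C)C(C)(C)C)[C@@H](O3)[C@]2(C)CC([Si](C)(C)C)=C(C(C)C)[C@@H]2C(=O)C1 | intermediate
13 | 4,6-diol from 12 | C[C@]1(O)[C@@H](O[Si]3(C(C)(C)C)C(C)(C)C)[C@@H](O3)[C@]2(C)CC([Si](C)(C)C)=C(C(C)C)[C@@H]2[C@H](O)C1 | intermediate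
14 | 4-(4-acetoxybenzoate) of 13 | C[C@]1(O)[C@@H](O[Si]3(C(C)(C)C)C(C)(C)C)[C@@H](O3)[C@]2(C)CC([Si](C)(C)C)=C(C(C)C)[C@@H]2[C@H](OC(=O)c2ccc(OC(C)=O)cc2)C1 | intermediate
15 | protodesilylated cyclopentene ester | C[C@]1(O)[C@@H](O[Si]3(C(C)(C)C)C(C)(C)C)[C@@H](O3)[C@]2(C)CC=C(C(C)C)[C@@H]2[C@H](OC(=O)c2ccc(OC(C)=O)cc2)C1 | intermediate
16 | tertiary cyclopentanol (3-OH cis to angular methyl) | C[C@]1(O)[C@@H](O[Si]3(C(C)(C)C)C(C)(C)C)[C@@H](O3)[C@]2(C)CC[C@](O)(C(C)C)[C@@H]2[C@H](OC(=O)c2ccc(OC(C)=O)cc2)C1 | intermediate
17 | 7,8-diol from 16 | C[C@]1(O)[C@@H](O)[C@@H](O)[C@]2(C)CC[C@](O)(C(C)C)[C@@H]2[C@H](OC(=O)c2ccc(OC(C)=O)cc2)C1 | intermediate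
18 | 7,8-cyclic thionocarbonate of 17 | C[C@]1(O)[C@@H](OC3=S)[C@@H](O3)[C@]2(C)CC[C@](O)(C(C)C)[C@@H]2[C@H](OC(=O)c2ccc(OC(C)=O)cc2)C1 | intermediate
19 | tertiary allylic alcohol with the 7,8-alkene | C[C@]1(O)C=C[C@]2(C)CC[C@](O)(C(C)C)[C@@H]2[C@H](OC(=O)c2ccc(OC(C)=O)cc2)C1 | intermediate
20 | transposed secondary allylic alcohol with the 6,7-alkene | CC1=C[C@@H](O)[C@]2(C)CC[C@](O)(C(C)C)[C@@H]2[C@H](OC(=O)c2ccc(OC(C)=O)cc2)C1 | intermediate
21 | 8-(3-methylbutanoate) of 20 | CC1=C[C@@H](OC(=O)CC(C)C)[C@]2(C)CC[C@](O)(C(C)C)[C@@H]2[C@H](OC(=O)c2ccc(OC(C)=O)cc2)C1 | intermediate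
22 | target | CC1=C[C@@H](OC(=O)CC(C)C)[C@]2(C)CC[C@](O)(C(C)C)[C@@H]2[C@H](OC(=O)c2ccc(O)cc2)C1 | target

**Count and risks**

Total step count: 16. Longest linear sequence: 14 (steps 1–4 and 7–16).

Step 7 carries the most risk. The allenylsilane may not add to the hindered β-carbon, the vinyl cation may lose silicon before ring closure, or TiCl4 may strip the silyl groups. The fallback sets out from 8 and uses known chemistry. The Kulinkovich reaction of methyl isobutyrate (EtMgBr, Ti(OiPr)4) gives 1-(propan-2-yl)cyclopropan-1-ol F1. Its zinc homoenolate (Et2Zn) is added to 8 under CuBr·SMe2 catalysis with TMSCl, anti to the γ-oxygen, to give the keto enol silyl ether F2. KN(SiMe3)2 and PhNTf2 convert the side-chain ketone to the (Z)-enol triflate F3. Palladium-catalysed intramolecular α-alkenylation of the enol silyl ether (Pd2(dba)3, P(t-Bu)3, CsF) closes the cis-fused cyclopentene and, with loss of the tertiary silyl ether, gives the cyclopentene hydroxy ketone F4. Me4NBH(OAc)3 gives the anti diol F5, and acylation with 4-acetoxybenzoyl chloride rejoins the route at 15.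

Step 14 may fail by ionisation of the perrhenate ester, which would cause elimination to a diene or erode the facial transfer. The fallback sets out from 19. Oxidative transposition with [C5H5NH][CrO3Cl] (Babler–Dauben oxidation) gives the enone F6. A CBS reduction with catecholborane then returns 20 under reagent control; the (S)-oxazaborolidine is chosen on the premise that the quaternary carbon acts as the large group.

Step 11 may fail through poor facial discrimination in the oxygen capture or through simple reduction of the alkene. The fallback sets out from 15. Epoxidation with m-CPBA/NaHCO3 on the convex face gives the epoxide F7. Li2NiBr4 opens it at the secondary carbon to the bromohydrin F8, and Bu3SnH with AIBN removes bromine to return 16.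

**Further compounds**

F1 | step 7 | 1-(propan-2-yl)cyclopropan-1-ol | CC(C)C1(O)CC1
F2 | step 7 | keto enol silyl ether from conjugate addition to 8 | C[C@]1(O[Si](C)(C)C)[C@@H](O[Si]3(C(C)(C)C)C(C)(C)C)[C@@H](O3)[C@](C)(CCC(=O)C(C)C)C=C(O[Si](C)(C)C)C1
F3 | step 7 | (Z)-enol triflate of F2 | C[C@]1(O[Si](C)(C)C)[C@@H](O[Si]3(C(C)(C)C)C(C)(C)C)[C@@H](O3)[C@](C)(C/C=C(\OS(=O)(=O)C(F)(F)F)C(C)C)C=C(O[Si](C)(C)C)C1
F4 | step 7 | cis-fused cyclopentene hydroxy ketone | C[C@]1(O)[C@@H](O[Si]3(C(C)(C)C)C(C)(C)C)[C@@H](O3)[C@]2(C)CC=C(C(C)C)[C@@H]2C(=O)C1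
F5 | step 7 | cyclopentene anti diol | C[C@]1(O)[C@@H](O[Si]3(C(C)(C)C)C(C)(C)C)[C@@H](O3)[C@]2(C)CC=C(C(C)C)[C@@H]2[C@H](O)C1
F6 | step 14 | transposed enone | CC1=CC(=O)[C@]2(C)CC[C@](O)(C(C)C)[C@@H]2[C@H](OC(=O)c2ccc(OC(C)=O)cc2)C1
F7 | step 11 | convex-face epoxide of 15 | C[C@]1(O)[C@@H](O[Si]3(C(C)(C)C)C(C)(C)C)[C@@H](O3)[C@]2(C)C[C@H]4O[C@@]4(C(C)C)[C@@H]2[C@H](OC(=O)c2ccc(OC(C)=O)cc2)C1
F8 | step 11 | bromohydrin from F7 | C[C@]1(O)[C@@H](O[Si]3(C(C)(C)C)C(C)(C)C)[C@@H](O3)[C@]2(C)C[C@H](Br)[C@](O)(C(C)C)[C@@H]2[C@H](OC(=O)c2ccc(OC(C)=O)cc2)C1
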